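## Structural features

The target 14 is an isoflavone: a benzene ring A fused along C4a–C8a to a 4-pyranone ring C (chromen-4-one), with aryl ring B joined to C3 by the single bond C3–C1'. It has no stereocentre. Ring A is hexasubstituted: C4a carries the C4 carbonyl, C8a the ring oxygen O1, and C5, C6, C7 and C8 each carry an oxygen, of which only the one on C6 is methylated. The C5 and C8 hydroxyls are para (a hydroquinone) and C7/C8 form a catechol, so ring A oxidises easily to the 5,8-quinone, above all in base. Ring C is unsubstituted at C2 and opens when hydroxide, alkoxide or amines add there. Ring B has a free 3'-hydroxyl beside two methyl ethers, so three methyl ethers (C6, C4', C5') must survive the unmasking of the C7 and C3' hydroxyls. The real difficulty is the regiodefined placement of five oxygen-bearing carbons in one benzene ring with C6 told apart from C7, since no free ring position is left for stepwise aromatic substitution. The key step uses the fact that C5–C6–C7–C8, oxygenated on every carbon with para hydroxyls at its ends, is the skeleton of a squaric ester after 1,2-addition, while C4a=C8a, C4=O and O1 already exist as C3=C2, C4=O and O1 of a 4-pyranone.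

## Logic of the disconnections

**14 to 13.** The two O–alkyl bonds on O7 and O3' are cut. Both temporary groups are the same secondary alkyl ether, so one Lewis-acid treatment removes both and nothing else has to change. The gain is that every phenol that must stay free during the ring construction (O5, O8) never needs protection. The forward step must cleave secondary alkyl ethers in the presence of three methyl ethers and must keep the polyphenol away from oxygen.

**13 to 10 (through 12 and 11).** The C8–C8a bond of ring A is cut and C5 is reconnected to C8, which turns ring A into a four-membered ring attached to a monocyclic pyranone. This removes the hexasubstituted benzene entirely: its four oxygenated carbons come as one unit and its other two carbons are an existing double bond of 10. The forward step demands that the ring-opened intermediate 11 has its ketene on the side of the pyranone double bond and closes onto it faster than it is consumed otherwise. 10 is kept as the free carbinol because its hydroxyl becomes the C5 hydroxyl and can hydrogen-bond to the pyranone carbonyl in the reactive conformer.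

**10 to 9.** The C–O bond at the ring carbon beside the carbinol carbon (future C6) is cut, replacing methoxy by the same secondary alkoxy group found on the neighbouring carbon. The reason is that 9 then derives from a symmetrical four-carbon reagent, and the two alkoxy carbons become electronically different only after the 1,2-addition. The forward step must exchange only the alkoxy group on the vinylogous ester carbon, under base mild enough for the pyranone and the carbinol.

**9 to 6 and 7 (through 8).** The bond between the carbinol carbon (future C5) and the pyranone carbon (future C4a) is cut. This is a carbonyl addition to one of two equivalent carbonyl groups of 7, so no regiochemical question arises. The gain is two pieces of similar size, one of them commercial. The demand is a pyranone-based organomagnesium species 8 that is formed and used cold enough not to attack its own ring, and mono-addition to 7.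

**6 to 5 and 3.** The C3–C1' bond between rings C and B is cut as a palladium-catalysed coupling of an aryl boronate with a vinylic bromide. The gain is that ring B arrives complete and the second bromine of 5 is kept as the handle for the next step. The demand is mono-coupling of a symmetrical dibromide.

**5 to 4.** Two C–Br bonds are cut; the forward step is a double α-bromination of a vinylogous ester, which can only occur at the two equivalent nucleophilic positions.

**3 to 2 to 1.** The C–B bond and then the O–alkyl bond are cut. The boron must enter at the one ring C–H that has no ortho substituent, which is what sterically governed C–H borylation delivers; classical electrophilic substitution would go ortho or para to an ether instead.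

## Other disconnections considered

**Alternative 1:** The cut is the C3–C4 bond of ring C, which leads back to the aldehyde–ketone A2 (a salicylaldehyde O-phenacyl ether; the aldehyde carbon is the future C4, the aryl ketone carbon the future C3). In the forward sense a triazolium-derived carbene and an amidine base turn the aldehyde carbon into an acyl anion equivalent that adds to the ketone and closes ring C as the racemic tertiary alcohol A1.

- In its favour: the intramolecular aldehyde–ketone benzoin on this kind of tether is an established route to 3-hydroxychroman-4-ones, it runs near room temperature without metals, and A2 is assembled convergently by O-alkylation. On precedent for the ring-forming event itself, this alternative is the better of the two plans.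
- Against it here: it does not touch the real problem. The pentaoxygenated, hexasubstituted benzaldehyde half of A2, with four differentiated oxygens, must be made by a long sequence on a benzene ring.
- The aldehyde of A2 lies between two ortho alkoxy groups and is electron-rich. Carbene addition would be slow, which gives the base time to start an aldol of the α-aryloxy ketone onto the aldehyde (Rap–Stoermer-type benzofuran formation).
- A1 is a tertiary α-hydroxy ketone, so the C2=C3 double bond needs a separate dehydration that cannot run as a simple base-induced β-elimination. The C3 stereocentre is made only to be destroyed, and four isopropyl ethers then remain to be cleaved.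
- Comparison: on structure, the chosen plan creates ring A with its four oxygens from one four-carbon unit, whereas this plan has to decorate a benzene ring. On mechanism, the alternative is ahead in precedent and mildness. On step economy, the chosen plan is ahead: the ring A aldehyde alone is likely to need about as many steps as the whole chosen route, and the end game (dehydration plus fourfold dealkylation) is longer than the single dealkylation of 13.

**Alternative 2:** The cut is the C4a–C5 bond of ring A, which leads back to the pyranone keto ester A4 (a mixture of stereoisomers at two centres of no consequence). Its side chain on the pyranone carbon that becomes C8a holds C8 (acetal-protected oxygen), C7 (ketone), C6 (methoxy) and C5 (ester). In the forward sense a base forms the extended enolate through the pyranone, the ring carbon destined to be C4a attacks the ester in a six-membered Claisen-type closure, and enolisation gives A3.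

- In its favour: like the chosen plan, it builds ring A instead of decorating it; on that central point the two plans are equals.
- The C6, C7 and C8 oxygens are differentiated by the way the chain is built, with no alkoxy exchange.
- Closures of pyranone-bound polyketide chains to 5-hydroxychromones are a known biomimetic reaction type.
- A3 carries acetal protecting groups that dilute acid removes, and the para-dihydroxy pattern is not exposed until the last step. Both points are better than in the chosen plan.
- Against it here: A4 is the burden. It is a 2,5-disubstituted 4-pyranone with a 1,3-dicarbonyl chain bearing three different oxygen substituents, to be assembled by acylation on a pyranone side chain, where O- versus C-acylation, retro-Claisen cleavage and self-condensation must all be managed.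
- The cyclisation uses strong base on a pyranone with a free position next to the ring oxygen, where addition and ring opening compete.
- Comparison: on structure, the two are equal in concept. On mechanism, the alternative's ionic closure is at least the equal of a pericyclic cascade with a new alkene partner. On step economy, the chosen plan takes its four oxygenated carbons from one commercial reagent and reaches 10 in six steps, while A4 needs a longer linear build-up, so the chosen plan should be clearly shorter.

**Alternative 3:** The cut opens ring C at O1–C8a and C4–C4a, which leads back to the silylaryl triflate A6 and the formyl arylacetate A7. In the forward sense fluoride-induced elimination from A6 gives the aryne A8. The enolate oxygen of A7 adds to the aryne carbon remote from the flanking isopropoxy group, and the aryl anion formed at C4a acylates on the ester to give A5.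

- In its favour: it is the most convergent of the four plans, and on convergence it is better than the chosen plan. Ring C and both ring-fusion bonds form in one mild, metal-free operation.
- The regiochemistry of addition to an aryne with one flanking alkoxy group is predictable and puts the anion where it is needed.
- Against it here: A5 has hydrogen at C8, and this is structural. An aryne with oxygen on both flanking carbons would lose the inductive bias that directs the addition.
- The C8 oxygen would therefore have to be introduced after ring closure, for example by persulfate oxidation para to a freed C5 hydroxyl. That is an extra operation on an electron-rich polyphenol and also threatens ring B.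
- A6 is a pentasubstituted benzene that needs its own multi-step synthesis.
- Enolates of β-dicarbonyl compounds tend to attack arynes through carbon, which would lead to insertion into the C–C bond and not to the chromone.
- Comparison: on structure, the chosen plan delivers the oxygens on C5 to C8 in one event, while this plan delivers three and leaves the hardest one for late oxidation. On mechanism, both rely on a reactive intermediate (ketene or aryne) whose fate hangs on one selectivity, so the risk is comparable. On step economy, the fragment union is shorter, but the synthesis of A6 and the oxidation after cyclisation should make the whole route longer than the chosen one.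

Key step: step 7

Remark on the chemistry: 10 and 13 map atom for atom onto 14 (cyclobutenone C1, C2, C3, C4 become C8, C7, C6, C5) and are used without structural change. The carbinol carbon of 9 and 10 and C8a of 12 are the only stereocentres on the route; all are racemic and all are erased before 13.

## Steps

Step 1
Reactants: 1 2,3-dimethoxyphenol
Product: 2 1,2-dimethoxy-3-(propan-2-yloxy)benzene
Conditions: 2-bromopropane (1.5 equiv), K2CO3, DMF, 60 °C
Reagents that add atoms: 2-bromopropane, CC(C)Br
Why: Williamson ether synthesis; the phenoxide is the only nucleophile and DMF favours substitution over elimination of the secondary bromide.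

Step 2
Reactants: 2 1,2-dimethoxy-3-(propan-2-yloxy)benzene
Product: 3 2-[3,4-dimethoxy-5-(propan-2-yloxy)phenyl]-4,4,5,5-tetramethyl-1,3,2-dioxaborolane
Conditions: B2pin2 (1.0 equiv), [Ir(OMe)(cod)]2 (1.5 mol %), 4,4'-di-tert-butyl-2,2'-bipyridine (3 mol %), THF, 80 °C
Reagents that add atoms: bis(pinacolato)diboron, CC1(C)OB(OC1(C)C)B1OC(C)(C)C(C)(C)O1
Why: Iridium-catalysed aromatic C–H borylation is governed by sterics; in this 1,2,3-trioxygenated ring only C5–H has no ortho substituent, so boron should enter para to the central methoxy group.

Step 3
Reactants: 4 4H-pyran-4-one
Product: 5 3,5-dibromo-4H-pyran-4-one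
Conditions: Br2 (2.2 equiv), CH2Cl2, 0 °C to rt; then Et3N (2.5 equiv), 0 °C
Reagents that add atoms: bromine, BrBr
Why: α-Bromination of a vinylogous ester by addition of bromine across each enol-ether double bond and base-induced loss of HBr; C3 and C5 are the only nucleophilic carbons and are equivalent.

Step 4
Reactants: 5 3,5-dibromo-4H-pyran-4-one; 3 2-[3,4-dimethoxy-5-(propan-2-yloxy)phenyl]-4,4,5,5-tetramethyl-1,3,2-dioxaborolane
Product: 6 3-bromo-5-[3,4-dimethoxy-5-(propan-2-yloxy)phenyl]-4H-pyran-4-one
Conditions: 5 (3 equiv), Pd(dppf)Cl2 (3 mol %), K3PO4, 1,4-dioxane/H2O (10:1), 60 °C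
Reagents that add atoms: none
Why: Suzuki–Miyaura cross-coupling; the two C–Br bonds of 5 are equivalent, so an excess of 5 (recovered afterwards) should hold double arylation down, and phosphate at moderate temperature spares the pyranone ring.

Step 5
Reactants: 6 3-bromo-5-[3,4-dimethoxy-5-(propan-2-yloxy)phenyl]-4H-pyran-4-one; 7 di-isopropyl squarate (3,4-di(propan-2-yloxy)cyclobut-3-ene-1,2-dione)
Product: 9 racemic 4-hydroxy-4-{5-[3,4-dimethoxy-5-(propan-2-yloxy)phenyl]-4-oxo-4H-pyran-3-yl}-2,3-di(propan-2-yloxy)cyclobut-2-en-1-one, via pyranonyl Grignard reagent 8 (not isolated)
Conditions: iPrMgCl·LiCl (1.05 equiv), THF, −40 °C, 30 min; then cannulation into 7 (1.5 equiv), THF, −78 °C; aq NH4Cl at −78 °C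
Reagents that add atoms: none
Why: Bromine–magnesium exchange on an sp2 C–Br bond activated by the neighbouring carbonyl (the behaviour of 3-halochromones and 5-halo-1,3-dioxin-4-ones) should give the carbonyl-chelated Grignard 8, which adds 1,2 to one of the two equivalent carbonyl groups of 7 under inverse addition. The new carbinol carbon is racemic and is lost in step 7, and the buffered cold quench avoids the acid-induced loss of the carbinol that such adducts undergo.

Step 6
Reactants: 9 racemic 4-hydroxy-4-{5-[3,4-dimethoxy-5-(propan-2-yloxy)phenyl]-4-oxo-4H-pyran-3-yl}-2,3-di(propan-2-yloxy)cyclobut-2-en-1-one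
Product: 10 racemic 4-hydroxy-3-methoxy-4-{5-[3,4-dimethoxy-5-(propan-2-yloxy)phenyl]-4-oxo-4H-pyran-3-yl}-2-(propan-2-yloxy)cyclobut-2-en-1-one
Conditions: NaOMe (0.2 equiv), MeOH/THF, −20 to 0 °C; then AcOH (0.2 equiv)
Reagents that add atoms: methanol, CO
Why: Transetherification of a vinylogous ester by addition–elimination: methoxide adds to C3, the β-carbon of the strained enone beside the carbinol, and expels isopropoxide. C2 is an enol-ether carbon α to the carbonyl with no acceptor character, so its isopropoxy group should stay, and the excess of methanol drives the exchange.

Step 7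
Reactants: 10 racemic 4-hydroxy-3-methoxy-4-{5-[3,4-dimethoxy-5-(propan-2-yloxy)phenyl]-4-oxo-4H-pyran-3-yl}-2-(propan-2-yloxy)cyclobut-2-en-1-one
Product: 13 5,8-dihydroxy-6-methoxy-3-[3,4-dimethoxy-5-(propan-2-yloxy)phenyl]-7-(propan-2-yloxy)-4H-chromen-4-one, via dienylketene 11 (not isolated), via cyclohexadienone 12 (not isolated)
Conditions: degassed p-xylene (0.02 M), 135 °C, Ar; aq Na2S2O4 wash
Reagents that add atoms: none
Why: Heating opens the cyclobutenone by a conrotatory 4π electrocyclic cleavage of the C1–C4 bond; the hydroxyl, the strongest donor on C4, rotates outward (torquoselectivity), so that in ketene 11 the pyranone ring lies cis to the ketene arm. The enol O–H of 11 can hydrogen-bond to the pyranone carbonyl, which turns the pyranone C2=C3 bond toward the ketene carbon. A thermal disrotatory 6π electrocyclisation (ketene C=C, enol C=C, pyranone C=C) then joins the ketene carbon to the pyranone carbon next to the ring oxygen; this is the C8–C8a bond and it closes the six-membered carbocycle, ring A, in 12. Enolisation of the C8a–H of 12 gives the aromatic hydroquinone 13 and makes the sequence irreversible. The closest known reaction type is the Moore rearrangement of squarate-derived 4-alkenyl-, 4-aryl- and 4-heteroaryl-4-hydroxycyclobutenones to hydroquinones; the enone double bond of a 4-pyranone is a new alkene partner within that class. No stereocentre remains: the carbinol carbon of 10 becomes sp2 on ring opening and the C8a centre of 12 is lost on tautomerisation. The step needs the ketene to form on the side of the pyranone C=C and to close faster than the hydroxyl captures it; outward rotation of the hydroxyl secures the first, and the methoxy group beside the carbinol carbon of 10 fixes C6–OMe and C7–O-isopropyl with no regiochemical choice left. Degassed solvent and the dithionite wash should keep 13 from oxidising to the 5,8-quinone.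

Step 8
Reactants: 13 5,8-dihydroxy-6-methoxy-3-[3,4-dimethoxy-5-(propan-2-yloxy)phenyl]-7-(propan-2-yloxy)-4H-chromen-4-one
Product: 14 5,7,8-trihydroxy-3-(3-hydroxy-4,5-dimethoxyphenyl)-6-methoxy-4H-chromen-4-one
Conditions: BCl3 (1 M in CH2Cl2, 6 equiv), CH2Cl2, −78 to 0 °C; then H2O, aq Na2S2O4, Ar
Reagents that add atoms: none
Why: Lewis-acid ether cleavage; BCl3 ionises secondary alkyl aryl ethers much faster than methyl ethers, so both isopropyl groups should leave as 2-chloropropane while the three methyl ethers stay, provided temperature and time are kept low. The reductive, oxygen-free work-up protects the tetraphenol.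

## Compound list

1 | 2,3-dimethoxyphenol | COc1cccc(O)c1OC | starting material
2 | 1,2-dimethoxy-3-(propan-2-yloxy)benzene | COc1cccc(OC(C)C)c1OC | intermediate
3 | 2-[3,4-dimethoxy-5-(propan-2-yloxy)phenyl]-4,4,5,5-tetramethyl-1,3,2-dioxaborolane | COc1cc(B2OC(C)(C)C(C)(C)O2)cc(OC(C)C)c1OC | intermediate
4 | 4H-pyran-4-one | O=c1ccocc1 | starting material
5 | 3,5-dibromo-4H-pyran-4-one | O=c1c(Br)cocc1Br | intermediate
6 | 3-bromo-5-[3,4-dimethoxy-5-(propan-2-yloxy)phenyl]-4H-pyran-4-one | O=c1c(Br)cocc1-c1cc(OC)c(OC)c(OC(C)C)c1 | intermediate
7 | di-isopropyl squarate (3,4-di(propan-2-yloxy)cyclobut-3-ene-1,2-dione) | CC(C)OC1=C(OC(C)C)C(=O)C1=O | starting material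
8 | chloro{5-[3,4-dimethoxy-5-(propan-2-yloxy)phenyl]-4-oxo-4H-pyran-3-yl}magnesium, LiCl complex | O=c1c([Mg]Cl)cocc1-c1cc(OC)c(OC)c(OC(C)C)c1 | intermediate (not isolated)
9 | racemic 4-hydroxy-4-{5-[3,4-dimethoxy-5-(propan-2-yloxy)phenyl]-4-oxo-4H-pyran-3-yl}-2,3-di(propan-2-yloxy)cyclobut-2-en-1-one | O=C1C(OC(C)C)=C(OC(C)C)C1(O)C1=COC=C(c2cc(OC)c(OC)c(OC(C)C)c2)C1=O | intermediate
10 | racemic 4-hydroxy-3-methoxy-4-{5-[3,4-dimethoxy-5-(propan-2-yloxy)phenyl]-4-oxo-4H-pyran-3-yl}-2-(propan-2-yloxy)cyclobut-2-en-1-one | O=C1C(OC(C)C)=C(OC)C1(O)C1=COC=C(c2cc(OC)c(OC)c(OC(C)C)c2)C1=O | intermediate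
11 | (3Z)-4-hydroxy-3-methoxy-4-{5-[3,4-dimethoxy-5-(propan-2-yloxy)phenyl]-4-oxo-4H-pyran-3-yl}-2-(propan-2-yloxy)buta-1,3-dien-1-one (hydroxyl anti to the ketene arm) | O=C=C(OC(C)C)/C(OC)=C(/O)C1=COC=C(c2cc(OC)c(OC)c(OC(C)C)c2)C1=O | intermediate (not isolated)
12 | racemic 5-hydroxy-6-methoxy-3-[3,4-dimethoxy-5-(propan-2-yloxy)phenyl]-7-(propan-2-yloxy)-8aH-chromene-4,8-dione | O=C1C(OC(C)C)=C(OC)C(O)=C2C(=O)C(c3cc(OC)c(OC)c(OC(C)C)c3)=COC12 | intermediate (not isolated)
13 | 5,8-dihydroxy-6-methoxy-3-[3,4-dimethoxy-5-(propan-2-yloxy)phenyl]-7-(propan-2-yloxy)-4H-chromen-4-one | COc1c(O)c2c(=O)c(-c3cc(OC)c(OC)c(OC(C)C)c3)coc2c(O)c1OC(C)C | intermediate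
14 | 5,7,8-trihydroxy-3-(3-hydroxy-4,5-dimethoxyphenyl)-6-methoxy-4H-chromen-4-one (5,7,8,3'-tetrahydroxy-6,4',5'-trimethoxyisoflavone) | COc1cc(-c2coc3c(O)c(O)c(OC)c(O)c3c2=O)cc(O)c1OC | target

## Step count and least certain steps

Total step count: 8. Longest linear sequence: 7 steps (steps 1, 2, 4, 5, 6, 7, 8, starting from 1); the pyranone branch (step 3) joins at step 4 and 7 enters at step 5.

**Step 7 (key step).** The enone double bond of the pyranone is a less willing 2π partner than the alkenes and arenes usual in this rearrangement. The most likely failure is that 11 is used up before the 6π closure, either by addition of its own hydroxyl to the ketene (butenolide formation) or by oligomerisation; oxidation of the hydroquinone during isolation is a second risk. Fallback, setting out from 10: silylation with chlorotrimethylsilane, Et3N and catalytic 4-(dimethylamino)pyridine in CH2Cl2 would give racemic 3-methoxy-4-{5-[3,4-dimethoxy-5-(propan-2-yloxy)phenyl]-4-oxo-4H-pyran-3-yl}-2-(propan-2-yloxy)-4-[(trimethylsilyl)oxy]cyclobut-2-en-1-one F1. This has no O–H to trap the ketene. Thermolysis of F1 in degassed xylene should give the mono-silylated, less oxidisable 8-hydroxy-6-methoxy-3-[3,4-dimethoxy-5-(propan-2-yloxy)phenyl]-7-(propan-2-yloxy)-5-[(trimethylsilyl)oxy]-4H-chromen-4-one F2. Brief treatment of F2 with dilute aqueous HCl in THF returns to the route at 13.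

**Step 5.** The exchange reagent may attack the pyranone (carbonyl addition or addition at the positions next to the ring oxygen) faster than it exchanges the bromine. The metallated pyranone may also open by β-elimination of the ring oxygen if it warms. Fallback, setting out from 6: copper-catalysed halogen exchange (CuI 10 mol %, NaI, N,N'-dimethylethylenediamine, 1,4-dioxane, 110 °C) would give 3-iodo-5-[3,4-dimethoxy-5-(propan-2-yloxy)phenyl]-4H-pyran-4-one F3. Its iodine–magnesium exchange with iPrMgCl·LiCl should be complete at −78 °C, where attack on the ring is slow. This returns to the route at 8, which is added to 7 as before.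

**Step 6.** Methoxide may open the pyranone ring at the carbon next to oxygen, or deprotonate the carbinol and trigger ring opening or an acyloin-type shift that scrambles the two alkoxy positions, in competition with the exchange. Fallback, setting out from 7, which fixes the methoxy group before the C–C bond is made: mono-saponification (NaOH, 1 equiv, aqueous THF, 0 °C, then acid) would give 3-hydroxy-4-(propan-2-yloxy)cyclobut-3-ene-1,2-dione F4. O-Methylation (iodomethane, Ag2O, CH2Cl2) would give 3-methoxy-4-(propan-2-yloxy)cyclobut-3-ene-1,2-dione F5. Addition of 8 to F5 at −78 °C at the carbonyl flanked by the smaller methoxy-bearing carbon returns to the route at 10. The regiocontrol rests only on the size difference of the two alkoxy groups, so the isomeric adduct would have to be separated.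

**Step 4.** The remaining C–Br bond of 6 is about as reactive as those of 5, so a second coupling competes; the electron-poor dibromide may also be degraded by the aqueous base. Fallback, setting out from 5 and 7, which replaces the statistical coupling by an inherently mono-selective exchange: iPrMgCl·LiCl (1 equiv, THF, −40 °C) would convert 5 into (5-bromo-4-oxo-4H-pyran-3-yl)chloromagnesium F6 (not isolated; a second exchange on an organomagnesium species is disfavoured). Addition of F6 to 7 at −78 °C would give racemic 4-(5-bromo-4-oxo-4H-pyran-3-yl)-4-hydroxy-2,3-di(propan-2-yloxy)cyclobut-2-en-1-one F7. Suzuki–Miyaura coupling of F7 with 3 (Pd(dppf)Cl2, K3PO4, aqueous 1,4-dioxane, 40 °C, well below the temperature of ring opening) returns to the route at 9.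

## Further compounds

F1 | step 7 | racemic 3-methoxy-4-{5-[3,4-dimethoxy-5-(propan-2-yloxy)phenyl]-4-oxo-4H-pyran-3-yl}-2-(propan-2-yloxy)-4-[(trimethylsilyl)oxy]cyclobut-2-en-1-one | O=C1C(OC(C)C)=C(OC)C1(O[Si](C)(C)C)C1=COC=C(c2cc(OC)c(OC)c(OC(C)C)c2)C1=O
F2 | step 7 | 8-hydroxy-6-methoxy-3-[3,4-dimethoxy-5-(propan-2-yloxy)phenyl]-7-(propan-2-yloxy)-5-[(trimethylsilyl)oxy]-4H-chromen-4-one | COc1c(O[Si](C)(C)C)c2c(=O)c(-c3cc(OC)c(OC)c(OC(C)C)c3)coc2c(O)c1OC(C)C
F3 | step 5 | 3-iodo-5-[3,4-dimethoxy-5-(propan-2-yloxy)phenyl]-4H-pyran-4-one | O=c1c(I)cocc1-c1cc(OC)c(OC)c(OC(C)C)c1
F4 | step 6 | 3-hydroxy-4-(propan-2-yloxy)cyclobut-3-ene-1,2-dione | CC(C)OC1=C(O)C(=O)C1=O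
F5 | step 6 | 3-methoxy-4-(propan-2-yloxy)cyclobut-3-ene-1,2-dione | COC1=C(OC(C)C)C(=O)C1=O
F6 | step 4 | (5-bromo-4-oxo-4H-pyran-3-yl)chloromagnesium, LiCl complex | O=c1c(Br)cocc1[Mg]Cl
F7 | step 4 | racemic 4-(5-bromo-4-oxo-4H-pyran-3-yl)-4-hydroxy-2,3-di(propan-2-yloxy)cyclobut-2-en-1-one | O=C1C(OC(C)C)=C(OC(C)C)C1(O)C1=COC=C(Br)C1=O
A1 | alternative 1 | racemic 3-hydroxy-6-methoxy-3-[3,4-dimethoxy-5-(propan-2-yloxy)phenyl]-5,7,8-tri(propan-2-yloxy)chroman-4-one | COc1c(OC(C)C)c(OC(C)C)c2OCC(O)(c3cc(OC)c(OC)c(OC(C)C)c3)C(=O)c2c1OC(C)C
A2 | alternative 1 | 5-methoxy-2-{2-[3,4-dimethoxy-5-(propan-2-yloxy)phenyl]-2-oxoethoxy}-3,4,6-tri(propan-2-yloxy)benzaldehyde | O=Cc1c(OC(C)C)c(OC)c(OC(C)C)c(OC(C)C)c1OCC(=O)c1cc(OC)c(OC)c(OC(C)C)c1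
A3 | alternative 2 | 5,7-dihydroxy-6-methoxy-8-(methoxymethoxy)-3-[3,4-dimethoxy-5-(methoxymethoxy)phenyl]-4H-chromen-4-one | COCOc1c(O)c(OC)c(O)c2c(=O)c(-c3cc(OC)c(OC)c(OCOC)c3)coc12
A4 | alternative 2 | methyl 2-methoxy-4-(methoxymethoxy)-4-{5-[3,4-dimethoxy-5-(methoxymethoxy)phenyl]-4-oxo-4H-pyran-2-yl}-3-oxobutanoate (mixture of stereoisomers) | COC(=O)C(OC)C(=O)C(OCOC)c1cc(=O)c(-c2cc(OC)c(OC)c(OCOC)c2)co1
A5 | alternative 3 | 6-methoxy-3-[3,4-dimethoxy-5-(propan-2-yloxy)phenyl]-5,7-di(propan-2-yloxy)-4H-chromen-4-one | COc1c(OC(C)C)cc2occ(-c3cc(OC)c(OC)c(OC(C)C)c3)c(=O)c2c1OC(C)C
A6 | alternative 3 | 4-methoxy-3,5-di(propan-2-yloxy)-2-(trimethylsilyl)phenyl trifluoromethanesulfonate | COc1c(OC(C)C)cc(OS(=O)(=O)C(F)(F)F)c([Si](C)(C)C)c1OC(C)C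
A7 | alternative 3 | methyl 2-[3,4-dimethoxy-5-(propan-2-yloxy)phenyl]-3-oxopropanoate | COC(=O)C(C=O)c1cc(OC)c(OC)c(OC(C)C)c1
A8 | alternative 3 | 1,2-didehydro-4-methoxy-3,5-di(propan-2-yloxy)benzene (aryne) | C1#CC(OC(C)C)=C(OC)C(OC(C)C)=C1
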